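Both six-membered rings of pyrrhoxanthin come from one (3+3) annulation. In the epoxycyclohexanol ring A (C1 gem-dimethyl carbon, C3 carbinol, C5/C6 epoxide carbons) the C3–C4 and C1–C6 bonds are made in one flask: a BINOL–Ti(OiPr)4-catalysed vinylogous Mukaiyama aldol of Chan's diene with 3-methylbut-3-enal sets C3, then SnCl4 lets the keto ester α-carbon (C6) capture the tertiary cation at C1. The step exploits the 1,3-relationship between the C3 carbinol and the quaternary C1, with C4–C5–C6 as a latent acetoacetate. The keto ester is elaborated to ring A (Sharpless epoxidation) and to the acetylenic ring B; two Stille couplings on a bromo(ylidene)butenolide complete the polyene.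

Key step: step 2

Remark on the chemistry: ring A carbons are numbered as in carotenoids (C6 bears the side chain); (R)-BINOL is assumed to direct the diene to the Re face of aldehyde 2, and the antipodal ligand is used if the sense proves opposite.

**Ring construction (common to both rings)**

Step 1
Reactants: 1 3-methylbut-3-en-1-ol
Product: 2 3-methylbut-3-enal
Conditions: Dess–Martin periodinane, CH2Cl2, 0 °C to rt; short-path distillation, used at once
Reagents that add atoms: none
Why: Dess–Martin oxidation of the primary alcohol under neutral conditions should give the aldehyde without moving the β,γ-double bond into conjugation.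

Step 2
Reactants: 2 3-methylbut-3-enal; 3 1-methoxy-1,3-bis(trimethylsilyloxy)buta-1,3-diene (Chan's diene)
Product: 5 methyl (4S)-4-hydroxy-2,2-dimethyl-6-oxocyclohexane-1-carboxylate, via open-chain aldol adduct 4 (not isolated)
Conditions: Ti(OiPr)4 (8 mol %), (R)-BINOL (8 mol %), 4 Å MS, THF, −78 °C to rt; THF exchanged for CH2Cl2 in the same flask, then SnCl4 (2 equiv), 0 °C to rt; aq. HCl work-up
Reagents that add atoms: none
Why: A BINOL–titanium-catalysed vinylogous Mukaiyama aldol joins the terminal (γ) carbon of the diene to the aldehyde carbon (C4–C3); after desilylation SnCl4 chelates the β-keto ester while HCl formed in the flask protonates the 2-methylallyl alkene to the tertiary cation at C1, which the enol α-carbon captures (C6–C1). The closest known reactions are the Ti(OiPr)4/BINOL aldol of Chan's diene with aldehydes and the SnCl4-mediated cyclization of olefinic β-keto esters to 2,2-dimethyl-6-oxocyclohexanecarboxylates, here run in one flask as a (3+3) annulation. The ring closes in a 6-(enolendo)-exo-trig mode with Markovnikov attack at the internal alkene carbon. C3 is set by the chiral titanium complex (Re-face attack gives the S carbinol) and is not touched by the cyclization, whereas the new α-carbon stereocenter (C6) is uncontrolled, enolizable and erased in step 4. The step needs γ- over α-attack of the diene (inherent to the bis-silyl dienol ether), C- over O-alkylation (the tin chelate presents carbon for six-ring closure, and O-alkylation to a tertiary enol ether should be reversible under the Lewis acid) and survival of the β-hydroxy ketone (0 °C, prompt silylation in step 3).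

Step 3
Reactants: 5 methyl (4S)-4-hydroxy-2,2-dimethyl-6-oxocyclohexane-1-carboxylate
Product: 6 methyl (4S)-4-[(tert-butyldimethylsilyl)oxy]-2,2-dimethyl-6-oxocyclohexane-1-carboxylate
Conditions: TBSCl, imidazole, DMF, rt
Reagents that add atoms: tert-butyldimethylsilyl chloride, CC(C)(C)[Si](C)(C)Cl
Why: Standard silylation of the secondary alcohol should protect the β-hydroxy ketone against elimination in the basic steps that follow.

Step 4
Reactants: 6 methyl (4S)-4-[(tert-butyldimethylsilyl)oxy]-2,2-dimethyl-6-oxocyclohexane-1-carboxylate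
Product: 7 methyl (4S)-4-[(tert-butyldimethylsilyl)oxy]-6,6-dimethyl-2-[(trifluoromethanesulfonyl)oxy]cyclohex-1-ene-1-carboxylate
Conditions: NaH, THF, 0 °C; then PhNTf2, 0 °C to rt
Reagents that add atoms: N-phenylbis(trifluoromethanesulfonimide), O=S(=O)(N(c1ccccc1)S(=O)(=O)C(F)(F)F)C(F)(F)F
Why: O-triflation of the sodium enolate of the β-keto ester should give the tetrasubstituted enol triflate, and deprotonation between the two carbonyl groups avoids E1cB loss of the silyloxy group.

Step 5
Reactants: 7 methyl (4S)-4-[(tert-butyldimethylsilyl)oxy]-6,6-dimethyl-2-[(trifluoromethanesulfonyl)oxy]cyclohex-1-ene-1-carboxylate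
Product: 8 methyl (4R)-4-[(tert-butyldimethylsilyl)oxy]-2,6,6-trimethylcyclohex-1-ene-1-carboxylate
Conditions: MeMgBr, Fe(acac)3 (5 mol %), THF/NMP, −30 °C
Reagents that add atoms: methylmagnesium bromide, C[Mg]Br
Why: Iron-catalysed Kumada-type coupling of the ester-activated enol triflate should install the C5 methyl group faster than the Grignard reagent attacks the ester (the descriptor changes only through priorities).

Step 6
Reactants: 8 methyl (4R)-4-[(tert-butyldimethylsilyl)oxy]-2,6,6-trimethylcyclohex-1-ene-1-carboxylate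
Product: 9 [(4R)-4-[(tert-butyldimethylsilyl)oxy]-2,6,6-trimethylcyclohex-1-en-1-yl]methanol
Conditions: i-Bu2AlH, CH2Cl2, −78 to 0 °C; aq. KNaC4H4O6 work-up
Reagents that add atoms: none
Why: Hydride reduction of the hindered conjugated ester should give the allylic alcohol that serves both rings, the silyl ether being inert.

**Ring A (epoxide end)**

Step 7
Reactants: 9 [(4R)-4-[(tert-butyldimethylsilyl)oxy]-2,6,6-trimethylcyclohex-1-en-1-yl]methanol
Product: 10 [(1R,4S,6R)-4-[(tert-butyldimethylsilyl)oxy]-2,2,6-trimethyl-7-oxabicyclo[4.1.0]heptan-1-yl]methanol (epoxide oxygen anti to the silyloxy group)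
Conditions: Ti(OiPr)4 (0.2 equiv), D-(−)-diethyl tartrate (0.25 equiv), t-BuOOH, 4 Å MS, CH2Cl2, −20 °C
Reagents that add atoms: tert-butyl hydroperoxide, CC(C)(C)OO
Why: Sharpless asymmetric epoxidation with the D-(−)-tartrate should deliver oxygen to the alkene face anti to the C3 silyloxy group, setting C5 and C6 together under reagent control.

Step 8
Reactants: 10 [(1R,4S,6R)-4-[(tert-butyldimethylsilyl)oxy]-2,2,6-trimethyl-7-oxabicyclo[4.1.0]heptan-1-yl]methanol
Product: 11 (1S,4S,6R)-4-[(tert-butyldimethylsilyl)oxy]-2,2,6-trimethyl-7-oxabicyclo[4.1.0]heptane-1-carbaldehyde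
Conditions: (n-Pr4N)RuO4 (5 mol %), NMO, 4 Å MS, CH2Cl2, rt
Reagents that add atoms: none
Why: Ley–Griffith oxidation is neutral, so the acid-labile epoxide should survive and the non-enolizable aldehyde cannot epimerize.

Step 9
Reactants: 12 dibromomethane; 13 tributyltin chloride
Product: 14 tributyl(dibromomethyl)stannane
Conditions: LiN(iPr)2, THF, −78 °C
Reagents that add atoms: none
Why: Deprotonation of dibromomethane and trapping of dibromomethyllithium by the tin chloride should give the reagent for Takai–Hodgson olefination.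

Step 10
Reactants: 11 (1S,4S,6R)-4-[(tert-butyldimethylsilyl)oxy]-2,2,6-trimethyl-7-oxabicyclo[4.1.0]heptane-1-carbaldehyde; 14 tributyl(dibromomethyl)stannane
Product: 15 tributyl{(E)-2-[(1S,4S,6R)-4-[(tert-butyldimethylsilyl)oxy]-2,2,6-trimethyl-7-oxabicyclo[4.1.0]heptan-1-yl]ethenyl}stannane
Conditions: CrCl2, LiI, THF/DMF, rt, dark
Reagents that add atoms: none
Why: Takai–Hodgson olefination via a gem-dichromium species should give the (E)-vinylstannane without base, which spares the epoxide and avoids an ethynyl epoxide that palladium could open to an allene.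

Step 11
Reactants: 15 tributyl{(E)-2-[(1S,4S,6R)-4-[(tert-butyldimethylsilyl)oxy]-2,2,6-trimethyl-7-oxabicyclo[4.1.0]heptan-1-yl]ethenyl}stannane
Product: 16 the C3 alcohol of 15, tributyl{(E)-2-[(1S,4S,6R)-4-hydroxy-2,2,6-trimethyl-7-oxabicyclo[4.1.0]heptan-1-yl]ethenyl}stannane
Conditions: Bu4NF, THF, 0 °C to rt
Reagents that add atoms: none
Why: Fluoride cleavage of the silyl ether leaves the vinylstannane and epoxide intact and frees the hydroxyl before the union, so no deprotection is needed on the polyene.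

**Ring B (acetylenic end)**

Step 12
Reactants: 9 [(4R)-4-[(tert-butyldimethylsilyl)oxy]-2,6,6-trimethylcyclohex-1-en-1-yl]methanol
Product: 17 (4R)-4-[(tert-butyldimethylsilyl)oxy]-2,6,6-trimethylcyclohex-1-ene-1-carbaldehyde
Conditions: MnO2, CH2Cl2, rt
Reagents that add atoms: none
Why: Selective oxidation of the allylic alcohol with MnO2 should give the enal.

Step 13
Reactants: 17 (4R)-4-[(tert-butyldimethylsilyl)oxy]-2,6,6-trimethylcyclohex-1-ene-1-carbaldehyde
Product: 18 tert-butyl{[(1R)-4-ethynyl-3,5,5-trimethylcyclohex-3-en-1-yl]oxy}dimethylsilane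
Conditions: TMSCHN2, n-BuLi, THF, −78 °C to rt
Reagents that add atoms: (trimethylsilyl)diazomethane, C[Si](C)(C)C=[N+]=[N-]
Why: Colvin rearrangement (addition of the lithiated diazomethane, Peterson elimination, 1,2-shift of the alkylidene carbene) should convert the hindered enal into the terminal enyne in one step.

Step 14
Reactants: 18 tert-butyl{[(1R)-4-ethynyl-3,5,5-trimethylcyclohex-3-en-1-yl]oxy}dimethylsilane
Product: 19 (1R)-4-ethynyl-3,5,5-trimethylcyclohex-3-en-1-ol
Conditions: Bu4NF, THF, rt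
Reagents that add atoms: none
Why: Fluoride desilylation of the secondary silyl ether frees the hydroxyl that carries the acetate of the target.

Step 15
Reactants: 19 (1R)-4-ethynyl-3,5,5-trimethylcyclohex-3-en-1-ol
Product: 20 (1R)-4-ethynyl-3,5,5-trimethylcyclohex-3-en-1-yl acetate
Conditions: Ac2O, pyridine, DMAP (cat.), CH2Cl2, rt
Reagents that add atoms: acetic anhydride, CC(=O)OC(C)=O
Why: Standard acylation installs the acetate early, since all later steps on this branch are non-basic and non-reducing.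

Step 16
Reactants: 21 ethyl acetoacetate
Product: 22 ethyl (2E)-3-[(trifluoromethanesulfonyl)oxy]but-2-enoate
Conditions: Tf2O, aq. Me4NOH, hexanes, 5 °C
Reagents that add atoms: trifluoromethanesulfonic anhydride, O=S(=O)(OS(=O)(=O)C(F)(F)F)C(F)(F)F
Why: Triflation of the non-chelated tetramethylammonium enolate should give the (E)-enol triflate with the triflate trans to the ester.

Step 17
Reactants: 22 ethyl (2E)-3-[(trifluoromethanesulfonyl)oxy]but-2-enoate
Product: 23 (2E)-4-hydroxybut-2-en-2-yl trifluoromethanesulfonate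
Conditions: i-Bu2AlH, CH2Cl2, −78 °C
Reagents that add atoms: none
Why: Low-temperature hydride reduction of the ester leaves the vinyl triflate untouched, which keeps hydride reagents off the acetate-bearing main line.

Step 18
Reactants: 20 (1R)-4-ethynyl-3,5,5-trimethylcyclohex-3-en-1-yl acetate; 23 (2E)-4-hydroxybut-2-en-2-yl trifluoromethanesulfonate
Product: 24 (1R)-4-[(3E)-5-hydroxy-3-methylpent-3-en-1-yn-1-yl]-3,5,5-trimethylcyclohex-3-en-1-yl acetate
Conditions: Pd(PPh3)4 (5 mol %), CuI (10 mol %), Et3N, THF, rt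
Reagents that add atoms: none
Why: Sonogashira coupling of the vinyl triflate proceeds with retention, placing the alkyne trans to the hydroxymethyl group as in the target.

Step 19
Reactants: 24 (1R)-4-[(3E)-5-hydroxy-3-methylpent-3-en-1-yn-1-yl]-3,5,5-trimethylcyclohex-3-en-1-yl acetate
Product: 25 (1R)-3,5,5-trimethyl-4-[(3E)-3-methyl-5-oxopent-3-en-1-yn-1-yl]cyclohex-3-en-1-yl acetate
Conditions: MnO2, CH2Cl2, rt
Reagents that add atoms: none
Why: Allylic oxidation with MnO2 should give the enynal without touching the acetate.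

Step 20
Reactants: 25 (1R)-3,5,5-trimethyl-4-[(3E)-3-methyl-5-oxopent-3-en-1-yn-1-yl]cyclohex-3-en-1-yl acetate; 14 tributyl(dibromomethyl)stannane
Product: 26 (1R)-3,5,5-trimethyl-4-[(3E,5E)-3-methyl-6-(tributylstannyl)hexa-3,5-dien-1-yn-1-yl]cyclohex-3-en-1-yl acetate
Conditions: CrCl2, LiI, THF/DMF, rt, dark
Reagents that add atoms: none
Why: Takai–Hodgson olefination of the enal should give the (E)-dienylstannane under conditions that spare the acetate.

**Butenolide core**

Step 21
Reactants: 27 propiolic acid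
Product: 28 (2E)-2,3-dibromoprop-2-enoic acid
Conditions: Br2, CHCl3, 0 °C to rt, dark
Reagents that add atoms: bromine, BrBr
Why: Anti addition of bromine to the alkyne should give the (E)-dibromide, in which the β-bromide is cis to the carboxyl group.

Step 22
Reactants: 28 (2E)-2,3-dibromoprop-2-enoic acid; 29 (2E)-3-methylpent-2-en-4-yn-1-ol
Product: 31 (5Z)-3-bromo-5-[(2E)-4-hydroxy-2-methylbut-2-en-1-ylidene]furan-2(5H)-one, via bromoenynoic acid 30 (not isolated)
Conditions: PdCl2(PPh3)2 (5 mol %), CuI (10 mol %), Et3N, MeCN, rt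
Reagents that add atoms: none
Why: Tandem Sonogashira coupling at the more reactive β-bromide followed by 5-exo-dig anti addition of the carboxylate across the alkyne should give the (Z)-ylidenebutenolide with the α-bromide retained.

Step 23
Reactants: 31 (5Z)-3-bromo-5-[(2E)-4-hydroxy-2-methylbut-2-en-1-ylidene]furan-2(5H)-one
Product: 32 (2E)-4-[(2Z)-4-bromo-5-oxofuran-2(5H)-ylidene]-3-methylbut-2-enal
Conditions: MnO2, CH2Cl2, rt, dark
Reagents that add atoms: none
Why: Allylic oxidation with MnO2 is neutral and should leave the enol lactone intact.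

Step 24
Reactants: 32 (2E)-4-[(2Z)-4-bromo-5-oxofuran-2(5H)-ylidene]-3-methylbut-2-enal
Product: 33 (5Z)-3-bromo-5-[(2E,4E)-5-iodo-2-methylpenta-2,4-dien-1-ylidene]furan-2(5H)-one
Conditions: CrCl2, CHI3, THF, 0 °C, dark
Reagents that add atoms: iodoform, IC(I)I
Why: Takai iodo-olefination should give the (E)-dienyl iodide, since divalent chromium does not insert into the vinylic C–Br bond or reduce the lactone under these conditions.

**Unions**

Step 25
Reactants: 33 (5Z)-3-bromo-5-[(2E,4E)-5-iodo-2-methylpenta-2,4-dien-1-ylidene]furan-2(5H)-one; 26 (1R)-3,5,5-trimethyl-4-[(3E,5E)-3-methyl-6-(tributylstannyl)hexa-3,5-dien-1-yn-1-yl]cyclohex-3-en-1-yl acetate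
Product: 34 (1R)-4-[(3E,5E,7E,9E)-11-[(2Z)-4-bromo-5-oxofuran-2(5H)-ylidene]-3,10-dimethylundeca-3,5,7,9-tetraen-1-yn-1-yl]-3,5,5-trimethylcyclohex-3-en-1-yl acetate
Conditions: Pd2(dba)3 (2.5 mol %), AsPh3, DMF, rt, dark
Reagents that add atoms: none
Why: Stille coupling, in which zerovalent palladium should insert into the alkenyl C–I bond much faster than into the C3–Br bond of the butenolide at rt, so one equivalent of stannane couples at the iodide with retention of both alkene geometries.

Step 26
Reactants: 34 the bromobutenolide polyene of step 25; 16 tributyl{(E)-2-[(1S,4S,6R)-4-hydroxy-2,2,6-trimethyl-7-oxabicyclo[4.1.0]heptan-1-yl]ethenyl}stannane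
Product: 35 pyrrhoxanthin (the target)
Conditions: Pd2(dba)3 (5 mol %), AsPh3, NMP, 40 °C, dark
Reagents that add atoms: none
Why: Stille coupling at the butenolide C–Br bond under neutral conditions should tolerate the free hydroxyl, the acetate and the hindered vinyl epoxide and form the last C–C bond with retention of the (E)-vinyl geometry.

**Compound list**

1 | 3-methylbut-3-en-1-ol | CC(=C)CCO | starting material
2 | 3-methylbut-3-enal | CC(=C)CC=O | intermediate
3 | 1-methoxy-1,3-bis(trimethylsilyloxy)buta-1,3-diene (Chan's diene; ketene acetal geometry immaterial) | COC(O[Si](C)(C)C)=CC(=C)O[Si](C)(C)C | starting material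
4 | methyl (5S)-5-hydroxy-7-methyl-3-oxooct-7-enoate (aldol adduct, present as its silyl and tin derivatives) | COC(=O)CC(=O)C[C@@H](O)CC(C)=C | intermediate (not isolated)
5 | methyl (4S)-4-hydroxy-2,2-dimethyl-6-oxocyclohexane-1-carboxylate (C1 epimers and enol form) | COC(=O)C1C(=O)C[C@@H](O)CC1(C)C | intermediate
6 | methyl (4S)-4-[(tert-butyldimethylsilyl)oxy]-2,2-dimethyl-6-oxocyclohexane-1-carboxylate | COC(=O)C1C(=O)C[C@@H](O[Si](C)(C)C(C)(C)C)CC1(C)C | intermediate
7 | methyl (4S)-4-[(tert-butyldimethylsilyl)oxy]-6,6-dimethyl-2-[(trifluoromethanesulfonyl)oxy]cyclohex-1-ene-1-carboxylate | COC(=O)C1=C(OS(=O)(=O)C(F)(F)F)C[C@@H](O[Si](C)(C)C(C)(C)C)CC1(C)C | intermediate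
8 | methyl (4R)-4-[(tert-butyldimethylsilyl)oxy]-2,6,6-trimethylcyclohex-1-ene-1-carboxylate | COC(=O)C1=C(C)C[C@@H](O[Si](C)(C)C(C)(C)C)CC1(C)C | intermediate
9 | [(4R)-4-[(tert-butyldimethylsilyl)oxy]-2,6,6-trimethylcyclohex-1-en-1-yl]methanol | OCC1=C(C)C[C@@H](O[Si](C)(C)C(C)(C)C)CC1(C)C | intermediate
10 | [(1R,4S,6R)-4-[(tert-butyldimethylsilyl)oxy]-2,2,6-trimethyl-7-oxabicyclo[4.1.0]heptan-1-yl]methanol | OC[C@@]12O[C@]1(C)C[C@@H](O[Si](C)(C)C(C)(C)C)CC2(C)C | intermediate
11 | (1S,4S,6R)-4-[(tert-butyldimethylsilyl)oxy]-2,2,6-trimethyl-7-oxabicyclo[4.1.0]heptane-1-carbaldehyde | O=C[C@@]12O[C@]1(C)C[C@@H](O[Si](C)(C)C(C)(C)C)CC2(C)C | intermediate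
12 | dibromomethane | BrCBr | starting material
13 | tributyltin chloride | CCCC[Sn](Cl)(CCCC)CCCC | starting material
14 | tributyl(dibromomethyl)stannane | CCCC[Sn](CCCC)(CCCC)C(Br)Br | intermediate
15 | tributyl{(E)-2-[(1S,4S,6R)-4-[(tert-butyldimethylsilyl)oxy]-2,2,6-trimethyl-7-oxabicyclo[4.1.0]heptan-1-yl]ethenyl}stannane | CCCC[Sn](CCCC)(CCCC)/C=C/[C@@]12O[C@]1(C)C[C@@H](O[Si](C)(C)C(C)(C)C)CC2(C)C | intermediate
16 | tributyl{(E)-2-[(1S,4S,6R)-4-hydroxy-2,2,6-trimethyl-7-oxabicyclo[4.1.0]heptan-1-yl]ethenyl}stannane (numbered as in 15) | CCCC[Sn](CCCC)(CCCC)/C=C/[C@@]12O[C@]1(C)C[C@@H](O)CC2(C)C | intermediate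
17 | (4R)-4-[(tert-butyldimethylsilyl)oxy]-2,6,6-trimethylcyclohex-1-ene-1-carbaldehyde | O=CC1=C(C)C[C@@H](O[Si](C)(C)C(C)(C)C)CC1(C)C | intermediate
18 | tert-butyl{[(1R)-4-ethynyl-3,5,5-trimethylcyclohex-3-en-1-yl]oxy}dimethylsilane | C#CC1=C(C)C[C@@H](O[Si](C)(C)C(C)(C)C)CC1(C)C | intermediate
19 | (1R)-4-ethynyl-3,5,5-trimethylcyclohex-3-en-1-ol | C#CC1=C(C)C[C@@H](O)CC1(C)C | intermediate
20 | (1R)-4-ethynyl-3,5,5-trimethylcyclohex-3-en-1-yl acetate | CC(=O)O[C@@H]1CC(C)=C(C#C)C(C)(C)C1 | intermediate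
21 | ethyl acetoacetate | CCOC(=O)CC(C)=O | starting material
22 | ethyl (2E)-3-[(trifluoromethanesulfonyl)oxy]but-2-enoate | CCOC(=O)/C=C(/OS(=O)(=O)C(F)(F)F)C | intermediate
23 | (2E)-4-hydroxybut-2-en-2-yl trifluoromethanesulfonate | OC/C=C(/OS(=O)(=O)C(F)(F)F)C | intermediate
24 | (1R)-4-[(3E)-5-hydroxy-3-methylpent-3-en-1-yn-1-yl]-3,5,5-trimethylcyclohex-3-en-1-yl acetate | CC(=O)O[C@@H]1CC(C)=C(C#C/C(C)=C/CO)C(C)(C)C1 | intermediate
25 | (1R)-3,5,5-trimethyl-4-[(3E)-3-methyl-5-oxopent-3-en-1-yn-1-yl]cyclohex-3-en-1-yl acetate | CC(=O)O[C@@H]1CC(C)=C(C#C/C(C)=C/C=O)C(C)(C)C1 | intermediate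
26 | (1R)-3,5,5-trimethyl-4-[(3E,5E)-3-methyl-6-(tributylstannyl)hexa-3,5-dien-1-yn-1-yl]cyclohex-3-en-1-yl acetate | CC(=O)O[C@@H]1CC(C)=C(C#C/C(C)=C/C=C/[Sn](CCCC)(CCCC)CCCC)C(C)(C)C1 | intermediate
27 | propiolic acid | C#CC(=O)O | starting material
28 | (2E)-2,3-dibromoprop-2-enoic acid | OC(=O)/C(Br)=C\Br | intermediate
29 | (2E)-3-methylpent-2-en-4-yn-1-ol | C#C/C(C)=C/CO | starting material
30 | (2E,6E)-2-bromo-8-hydroxy-6-methylocta-2,6-dien-4-ynoic acid | OC(=O)/C(Br)=C\C#C/C(C)=C/CO | intermediate (not isolated)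
31 | (5Z)-3-bromo-5-[(2E)-4-hydroxy-2-methylbut-2-en-1-ylidene]furan-2(5H)-one | OC/C=C(C)/C=C2C=C(Br)C(=O)O/2 | intermediate
32 | (2E)-4-[(2Z)-4-bromo-5-oxofuran-2(5H)-ylidene]-3-methylbut-2-enal | O=C/C=C(C)/C=C2C=C(Br)C(=O)O/2 | intermediate
33 | (5Z)-3-bromo-5-[(2E,4E)-5-iodo-2-methylpenta-2,4-dien-1-ylidene]furan-2(5H)-one | I/C=C/C=C(C)/C=C2C=C(Br)C(=O)O/2 | intermediate
34 | (1R)-4-[(3E,5E,7E,9E)-11-[(2Z)-4-bromo-5-oxofuran-2(5H)-ylidene]-3,10-dimethylundeca-3,5,7,9-tetraen-1-yn-1-yl]-3,5,5-trimethylcyclohex-3-en-1-yl acetate | CC(=O)O[C@@H]1CC(C)=C(C#C/C(C)=C/C=C/C=C/C=C(C)/C=C2C=C(Br)C(=O)O/2)C(C)(C)C1 | intermediate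
35 | pyrrhoxanthin | CC(=O)O[C@@H]1CC(C)=C(C#C/C(C)=C/C=C/C=C/C=C(C)/C=C2C=C(/C=C/[C@@]34O[C@]3(C)C[C@@H](O)CC4(C)C)C(=O)O/2)C(C)(C)C1 | target

**Summary**

Total step count: 26. Longest linear sequence: 15 steps (steps 1–6, 12–15, 18–20, 25 and 26).

Steps most likely to fail:

Step 2. The one-flask annulation may suffer from poor facial selectivity in the aldol with an enolizable β,γ-unsaturated aldehyde, from migration of the aldehyde double bond into conjugation, or from O-cyclization, lactonization or dehydration of the free β-hydroxy ketone during the Lewis acid stage. The fallback makes the two bonds in separate operations on a protected substrate. From 2, a vinylogous Mukaiyama aldol with 2,2-dimethyl-6-methylene-4-(trimethylsilyloxy)-4H-1,3-dioxine under a chiral BINOL-derived titanium Schiff-base catalyst (Et2O, 0 °C, acidic work-up) should give the dioxinone aldol (S)-6-(2-hydroxy-4-methylpent-4-en-1-yl)-2,2-dimethyl-4H-1,3-dioxin-4-one F1. Silylation (TBSCl, imidazole) gives its silyl ether F2. Thermolysis in toluene/MeOH at 110 °C (acylketene trapping) gives methyl (5S)-5-[(tert-butyldimethylsilyl)oxy]-7-methyl-3-oxooct-7-enoate F3. SnCl4 in CH2Cl2 then closes the ring as an isolated cation–olefin cyclization of a keto ester without a free hydroxyl, and the route is rejoined at 6.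

Step 25. Discrimination between the alkenyl iodide and the butenolide bromide may be incomplete, leading to double coupling or oligomers. The fallback reverses the order of the unions so that no second halide is present. From 32, Stille coupling with 16 at the C–Br bond (Pd2(dba)3, AsPh3) should give the ring A enal (2E)-4-[(2Z)-4-{(E)-2-[(1S,4S,6R)-4-hydroxy-2,2,6-trimethyl-7-oxabicyclo[4.1.0]heptan-1-yl]ethenyl}-5-oxofuran-2(5H)-ylidene]-3-methylbut-2-enal F4. Takai iodo-olefination (CrCl2, CHI3) gives the corresponding (E)-dienyl iodide F5. Stille coupling of F5 with 26 rejoins the route at 35.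

Step 22. The tandem process may give over-coupling at the butenolide bromide, 6-endo closure to the pyranone or loss of ylidene geometry. The fallback separates coupling from lactonization and changes the cyclization metal. From 28, acid-catalysed esterification (MeOH, H2SO4) gives methyl (2E)-2,3-dibromoprop-2-enoate F6. β-Selective Sonogashira coupling with 29 gives methyl (2E,6E)-2-bromo-8-hydroxy-6-methylocta-2,6-dien-4-ynoate F7. Saponification (LiOH, THF/H2O) gives acid 30, now isolated. AgNO3-catalysed 5-exo-dig lactonization in acetone, which favours the five-membered (Z)-ylidene lactone, rejoins the route at 31.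

Further compounds

F1 | step 2 | (S)-6-(2-hydroxy-4-methylpent-4-en-1-yl)-2,2-dimethyl-4H-1,3-dioxin-4-one | O=C1C=C(C[C@@H](O)CC(C)=C)OC(C)(C)O1
F2 | step 2 | (S)-6-{2-[(tert-butyldimethylsilyl)oxy]-4-methylpent-4-en-1-yl}-2,2-dimethyl-4H-1,3-dioxin-4-one | O=C1C=C(C[C@@H](O[Si](C)(C)C(C)(C)C)CC(C)=C)OC(C)(C)O1
F3 | step 2 | methyl (5S)-5-[(tert-butyldimethylsilyl)oxy]-7-methyl-3-oxooct-7-enoate | COC(=O)CC(=O)C[C@@H](O[Si](C)(C)C(C)(C)C)CC(C)=C
F4 | step 25 | (2E)-4-[(2Z)-4-{(E)-2-[(1S,4S,6R)-4-hydroxy-2,2,6-trimethyl-7-oxabicyclo[4.1.0]heptan-1-yl]ethenyl}-5-oxofuran-2(5H)-ylidene]-3-methylbut-2-enal | O=C/C=C(C)/C=C2C=C(/C=C/[C@@]34O[C@]3(C)C[C@@H](O)CC4(C)C)C(=O)O/2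
F5 | step 25 | (5Z)-3-{(E)-2-[(1S,4S,6R)-4-hydroxy-2,2,6-trimethyl-7-oxabicyclo[4.1.0]heptan-1-yl]ethenyl}-5-[(2E,4E)-5-iodo-2-methylpenta-2,4-dien-1-ylidene]furan-2(5H)-one | I/C=C/C=C(C)/C=C2C=C(/C=C/[C@@]34O[C@]3(C)C[C@@H](O)CC4(C)C)C(=O)O/2
F6 | step 22 | methyl (2E)-2,3-dibromoprop-2-enoate | COC(=O)/C(Br)=C\Br
F7 | step 22 | methyl (2E,6E)-2-bromo-8-hydroxy-6-methylocta-2,6-dien-4-ynoate | COC(=O)/C(Br)=C\C#C/C(C)=C/CO
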